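## Analysis of the target

The target is an unsymmetrical bis-triterpenoid. A 24-nor-friedelane of the 6-oxopristimerol type (aromatic ring A with O2 and O3, C6 ketone conjugated with C7=C8, C29 methyl ester on C20; unprimed locants) is tied through a 1,4-dioxane to ring A' of tingenone (primed locants), with O3 bound to C4' and O2 to C3'. The unprimed half has six stereocentres (C9, C13, C14, C17, C18, C20), five of them quaternary and methyl-bearing. C25 and C26 are β and syn-axial on ring C, C27 is α and trans to C26, and rings D/E are cis-fused with C28 and H18 β. On C20 the methyl C30 is β and the ester α, so the three carbon residues C16, C13 and C29 all sit on the α face of ring E. The primed half adds the six centres of tingenone and two new ones, C3' (hemiketal) and C4', whose oxygens are cis on the face of C25'. The C3' hemiketal next to the C2' ketone, the cross-conjugated trienone, the epimerisable C20' beside the C21' ketone and the aryl vinyl ketone of ring B are all sensitive, so the two halves must be joined last and under neutral conditions. The difficulty is the density of quaternary carbons: C13–C14 (with C9 and C17 beside them) cannot be joined by bimolecular alkylation, and C20 carries a methyl and an ester of similar size, so it gives no useful induction across ring E. The strategy rests on the pair C13/C14 of ring D. C14 carries C8 and C13 carries C12; if C8 is read as a carboxyl carbon and C12=C11 as a vinyl group, the C13–C14 bond is the new σ bond of an ester-enolate Claisen rearrangement, and the other four atoms of ring D (C15–C16–C17–C18) are the tether that makes the ester a ten-membered lactone.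

## Retrosynthetic reasoning

**Dioxane (O3–C4' and O2–C3').** Cutting both C–O bonds of 40 gives catechol 37 and tingenone 38, two complete triterpenoids. The cut is made here because the hemiketal and the quinoid half would not survive earlier steps. Forward, 37 is oxidised to o-quinone 39, which adds as a heterodiene across the C3'=C4' enol of 38. C4' should bond to O3, because the phenoxide that develops at O2 is conjugated with the C6 ketone.

**Oxidation level of ring B.** The C6 ketone and C7=C8 of 37 are taken back through 36 and 34 to the saturated benzylic ring B of 33. This removes the enone as a synthetic problem and leaves a ring B that a cationic closure can make.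

**C9–C10.** The benzylic quaternary C9 of 33 is cut from the arene, giving tertiary alcohol 32. Forward, a C9 cation is captured by the arene carbon para to the C3 methoxy group. The axial C26 methyl forces attack from the α face, which is the configuration the target needs.

**C7–C8.** Alcohol 32 is cut into ketone 26 and aryl alkyne 29 (made from 27). This is the convergent point where the whole ring A carbon set arrives in one addition to the C8 carbonyl.

**Ring C (C9–C11 and C8–C9).** Ketone 26 is opened at C9–C11 to iodide 25 and then traced back through 24 and 22 to acid 20. The C8 carboxyl becomes an ethyl ketone that supplies C9 and C25. The vinyl group becomes the C11 electrophile. Both handles are exactly what the key step leaves.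

**C13–C14 (key).** Acid 20 is traced to lactone 17 through silyl ketene acetal 18. A [3,3] shift is chosen because it joins two fully substituted carbons in a unimolecular, concerted step and leaves C8 and C12 anti on ring D, as ring C needs.

**Lactone C8–O.** Lactone 17 is opened to hydroxy acid 15; forward this is a macrolactonisation helped by the (E)-alkene and the cis-disubstituted ring E.

**C15–C16.** Ester 14 is cut into neopentyl iodide 12 and acceptor 13. A radical addition is chosen because the C16 carbon is neopentyl and closed to ionic substitution. C14 is left uncontrolled because it becomes planar in 18.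

**C16 and C29 as one bridge.** The C16 alcohol and C29 carboxyl of 10 are reconnected to the C29=C16 enol ether of bicyclo[2.2.2]octene 8 and so to 5. The three α substituents of ring E (C16, C13, C29) then become one bridge plus one endo substituent of a bicycle. Their relative configuration, including the otherwise uncontrollable C20, follows from the geometry of a cycloaddition.

**Ring E.** Bicycle 5 is cut into achiral siloxydiene 3 and dienophile 4; 3 comes from enone 1 in two enolate steps. Forward, one catalytic enantioselective Diels–Alder reaction sets C17, C18 and C20.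

## Alternatives that were turned down

**Alternative 1:** The disconnection is at C8'–C9' and C13'–C14' of the primed half. Forward, a 14-membered macrocycle carrying the C7' enone and a C9'=C11'–C12'=C13' diene undergoes a transannular Diels–Alder reaction to the pentacycle A1.
- For it: two bonds, rings B', C' and D' and three quaternary centres arise in one step. On bonds and rings per step it is stronger than the chosen route.
- Against it: both new bonds end at fully substituted carbons (diene termini C9' and C13', dienophile carbon C14'), which is a very demanding cycloaddition. The macrocycle needs three trisubstituted alkenes of defined geometry. A1 still carries C11'=C12' and a C7' ketone that must be reworked into the quinone methide.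
- Comparison: it builds the half that is available as 38 and leaves the ester half unsolved. The chosen strategy puts its one congested bond into a ten-membered precursor that is 12 steps from simple materials, and it is applied to the half that has to be made.

**Alternative 2:** The disconnection is at C3'–C4', inside the finished dimer. Forward, KN(SiMe3)2 deprotonates C4' of a ten-membered aryl lactone (3',4'-seco), and the anion adds through C4' to the lactone carbonyl, closing ring A' and the dioxane to give the bis-ketal A2.
- For it: which oxygen binds which carbon is fixed before the ring closes. On regiocontrol of the union it is stronger than the final cycloaddition chosen here.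
- Against it: the seco-lactone requires ring A' of the tingenone series to be opened or built anew. C4' (and with it C3') is created from a delocalised anion across a ten-membered ring with no nearby element to choose the face. Two ketals must be removed next to an acid-sensitive hemiketal. It does not address C13–C14 at all.
- Comparison: the chosen route unites the halves in one protecting-group-free step and relies on the electronic bias of 39 for regiochemistry.

**Alternative 3:** The disconnection is the friedo backbone itself. Forward, CF3SO3H protonates C12' of a 24-nor-olean-12-ene with a dimethoxy-diene ring A; three methyl shifts and one hydride shift follow, and aromatisation of ring A ends the cascade at A3.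
- For it: suprafacial 1,2-shifts would set C9', C13' and C14' stereospecifically in one operation from an abundant skeleton. In centres set per step it is stronger than the chosen route.
- Against it: the cascade runs against the usual acid-driven drift of friedelanes toward oleananes and is paid for only by the final aromatisation. The first cation has faster exits by proton loss. The oleanane ring E with its geminal methyls must be converted into the 20'-methyl-21'-ketone. It again makes the half that can be bought.
- Comparison: the chosen key step is concerted with a closed transition state and one identifiable selectivity issue, not a cascade with several branch points.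

Key step: step 13

Remark on the chemistry: tingenone 38 is assumed to be purchased as the natural product and is not synthesised.
Remark on the chemistry: C14 in 14–17 is carried as both epimers, because it becomes planar in ketene acetal 18; both converge on 20.
Remark on the chemistry: carbons of the ester half keep their friedelane locants from compound 3 on; β is the face of ring E that carries C28 and C30.

## Steps

Step 1
Reactants: 1 3-methylcyclohex-2-en-1-one
Product: 2 rac-3,6-dimethylcyclohex-2-en-1-one
Conditions: LiN(iPr)2, THF, −78 °C; MeI, −78 to 0 °C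
Reagents that add atoms: iodomethane, CI
Why: Kinetic α′-deprotonation of the enone and C-methylation of the cross-conjugated enolate (enolate alkylation); the new centre is racemic and is erased in step 2.

Step 2
Reactants: 2 rac-3,6-dimethylcyclohex-2-en-1-one
Product: 3 2-(tert-butyldimethylsilyloxy)-1,4-dimethylcyclohexa-1,3-diene
Conditions: LiN(iPr)2, THF, −78 °C; tBuMe2SiOSO2CF3
Reagents that add atoms: tert-butyldimethylsilyl trifluoromethanesulfonate, CC(C)(C)[Si](C)(C)OS(=O)(=O)C(F)(F)F
Why: A second kinetic α′-deprotonation and O-silylation gives the cross-conjugated 2-siloxydiene; the diene is achiral, with C20 and C17 as its methyl-bearing termini and C29 as the siloxy carbon.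

Step 3
Reactants: 3 2-(tert-butyldimethylsilyloxy)-1,4-dimethylcyclohexa-1,3-diene; 4 methyl vinyl ketone
Product: 5 endo-1-[1,4-dimethyl-5-(tert-butyldimethylsilyloxy)bicyclo[2.2.2]oct-5-en-2-yl]ethanone (bridgeheads C17 and C20; acetyl on C18 syn to the C29=C16 bridge; enantiomer as in the compound list)
Conditions: 4 (1.5 equiv), (S)-o-tolyl-oxazaborolidine C24H24BNO·HN(SO2CF3)2 (10 mol %), CH2Cl2, −78 °C
Reagents that add atoms: none
Why: Catalytic enantioselective Diels–Alder reaction with a chiral oxazaborolidinium Lewis acid; the siloxy group directs the acetyl-bearing carbon para to C29 (bonds C17–C18 and C19–C20). Suprafacial addition puts C16 and C29 on one face of ring E and the endo rule puts the acetyl on the same face, so C17, C18 and C20 are set together. The catalyst selects the enantiomer; its sense of induction is to be confirmed on 5 and the mirror-image catalyst taken if needed.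

Step 4
Reactants: 5 endo-bicyclic methyl ketone
Product: 6 ethyl (E)-3-[1,4-dimethyl-5-(tert-butyldimethylsilyloxy)bicyclo[2.2.2]oct-5-en-2-yl]but-2-enoate
Conditions: (EtO)2P(O)CH2CO2Et, NaH, THF, 0 to 66 °C
Reagents that add atoms: triethyl phosphonoacetate, CCOC(=O)CP(=O)(OCC)OCC
Why: Horner–Wadsworth–Emmons olefination of a hindered methyl ketone; the ester ends trans to the bulky bicyclic residue, giving the (E)-C12=C13 alkene. The endo acetyl is expected to be the more stable epimer, so C18 should not drift.

Step 5
Reactants: 6 ethyl (E)-enoate
Product: 7 (E)-3-[1,4-dimethyl-5-(tert-butyldimethylsilyloxy)bicyclo[2.2.2]oct-5-en-2-yl]but-2-en-1-ol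
Conditions: iBu2AlH, CH2Cl2, −78 °C
Reagents that add atoms: none
Why: 1,2-Reduction of the conjugated ester to the C11 allylic alcohol; it is done here because no other ester is yet present, and the silyl enol ether is inert to the hydride.

Step 6
Reactants: 7 allylic alcohol
Product: 8 (E)-3-[1,4-dimethyl-5-(tert-butyldimethylsilyloxy)bicyclo[2.2.2]oct-5-en-2-yl]but-2-en-1-yl acetate
Conditions: Ac2O, pyridine, 4-(dimethylamino)pyridine (cat.), CH2Cl2, 23 °C
Reagents that add atoms: acetic anhydride, CC(=O)OC(C)=O
Why: Acylation protects C11–OH through steps 7–10 and lowers the reactivity of C12=C13 toward ozone; the acetate is later removed in the same operation as the C8 ester.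

Step 7
Reactants: 8 allylic acetate
Product: 10 3-[(E)-4-acetoxybut-2-en-2-yl]-4-(hydroxymethyl)-1,4-dimethylcyclohexane-1-carboxylic acid (CO2H and butenyl and CH2OH all α; both methyls β), via aldehyde silyl ester 9 (not isolated)
Conditions: O3 (1 equiv), CH2Cl2–MeOH, pyridine, −78 °C; NaBH4, −78 to 0 °C; aq. citric acid
Reagents that add atoms: ozone, [O-][O+]=O
Why: Ozonolysis of the silyl enol ether cleaves C29=C16 into differentiated termini, the C29 silyl ester and the C16 aldehyde, and opens the bicycle to ring E. The strained, electron-rich enol ether should react well before the trisubstituted allylic-acetate alkene. NaBH4 reduces the aldehyde and work-up frees the acid.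

Step 8
Reactants: 10 hydroxy acid
Product: 11 methyl 3-[(E)-4-acetoxybut-2-en-2-yl]-4-(hydroxymethyl)-1,4-dimethylcyclohexane-1-carboxylate
Conditions: Me3SiCHN2, PhMe–MeOH, 0 °C
Reagents that add atoms: (trimethylsilyl)diazomethane, C[Si](C)(C)C=[N+]=[N-]
Why: Esterification of the carboxylic acid by the diazoalkane installs the C29 methyl ester of the target; the alcohol and the acetate do not react.

Step 9
Reactants: 11 hydroxy ester
Product: 12 methyl 3-[(E)-4-acetoxybut-2-en-2-yl]-4-(iodomethyl)-1,4-dimethylcyclohexane-1-carboxylate
Conditions: I2, PPh3, imidazole, PhMe, 90 °C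
Reagents that add atoms: iodine, II
Why: Appel-type iodination; the neopentyl C16 needs heat but the oxyphosphonium leaving group makes the substitution workable, and the product is the radical precursor.

Step 10
Reactants: 12 neopentyl iodide; 13 methyl methacrylate
Product: 14 methyl 3-[(E)-4-acetoxybut-2-en-2-yl]-4-(4-methoxy-3-methyl-4-oxobutyl)-1,4-dimethylcyclohexane-1-carboxylate (both C14 epimers)
Conditions: 13 (10 equiv), Bu3SnH (slow addition), AIBN, PhH, 80 °C
Reagents that add atoms: none
Why: Giese radical conjugate addition forms C15–C16 at a neopentyl carbon that is closed to substitution. Cyclisation of the C16 radical onto C12=C13 would be 5-endo or 4-exo and should not compete. C14 is formed without control, which is immaterial.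

Step 11
Reactants: 14 diester acetate
Product: 15 4-[2-[(E)-4-hydroxybut-2-en-2-yl]-4-(methoxycarbonyl)-1,4-dimethylcyclohexyl]-2-methylbutanoic acid (both C14 epimers)
Conditions: LiOH, THF–MeOH–H2O, 23 °C; aq. HCl
Reagents that add atoms: lithium hydroxide, [Li+].[OH-]
Why: Saponification removes the acetate and the C8 methyl ester; the C29 ester on the quaternary C20 is much slower and should survive.

Step 12
Reactants: 15 hydroxy acid
Product: 17 ten-membered (E)-allylic lactone fused to ring E at C17–C18 (C8 carbonyl and O–C11 and C12=C13 in the ring; C29 methyl ester; both C14 epimers), via mixed anhydride 16 (not isolated)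
Conditions: 2,4,6-Cl3C6H2COCl, Et3N, THF, 23 °C; slow addition to 4-(dimethylamino)pyridine, PhMe, 80 °C (1 mM)
Reagents that add atoms: none
Why: Yamaguchi macrolactonisation through the mixed anhydride; the (E)-trisubstituted alkene and the cis-1,2-disubstituted ring E remove rotors and turn the chain ends toward each other, and high dilution disfavours the diolide.

Step 13
Reactants: 17 ten-membered allylic lactone
Product: 20 ring D/E cis-bicyclic acid (14α-carboxyl and 14β-methyl; 13α-methyl and 13β-vinyl; 17β-methyl; 18β-H; 20β-methyl and 20α-CO2Me), via silyl ketene acetal 18 (not isolated), via trimethylsilyl ester 19 (not isolated)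
Conditions: Me3SiCl–Et3N, then LiN(iPr)2, THF–HMPA, −78 °C; 23 to 60 °C; 1 M HCl
Reagents that add atoms: none
Why: LiN(iPr)2 removes the C14 hydrogen, the only enolisable one since C20 is quaternary, and Me3SiCl traps the enolate as ketene acetal 18; the array C14=C8–O–C11–C12=C13 then undergoes a concerted [3,3] shift that forms C13–C14 and breaks O–C11. This is the Ireland–Claisen rearrangement in its ring-contracting form, the closest known type being the contraction of macrocyclic allylic lactones to 2-alkenylcycloalkanecarboxylic acids. Ring D closes transannularly as the six-membered ring spanned by C15–C16–C17–C18, in a chair–chair (trans-decalin-like) array of pericyclic chair and nascent cyclohexane, the topology of the Cope rearrangement of (E,E)-cyclodeca-1,5-dienes. C14 is set relative to C13 by the ketene acetal geometry: only the isomer with C15 anti to the ring oxygen puts both ring bonds equatorial and both methyls axial, hence trans, while the isomer with C15 syn to the ring oxygen would give the cis-dimethyl epimer through its own chair. A ten-membered ring tolerates both isomers, so the geometry is not left to the ring but sought by enolisation in THF–HMPA, where the larger α-residue goes cis to the oxygen that is silylated; the (E)-alkene places C18 equatorial. C13 is set by C17 and C18: the array leading to the natural face keeps C28 equatorial on the new ring, whereas the other face forces C28 syn-axial to C27 and C19 syn-axial to C26. The step must also tolerate two fully substituted termini; the unimolecular, concerted bond formation is what makes that bond accessible, and acyclic ester-enolate Claisen rearrangements are known to join two quaternary carbons.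

Step 14
Reactants: 20 bicyclic acid
Product: 22 ethyl ketone (14α-propanoyl; C8 carbonyl with C9 and C25), via acid chloride 21 (not isolated)
Conditions: (COCl)2, DMF (cat.), CH2Cl2, 23 °C; Et2CuLi, Et2O, −78 °C
Reagents that add atoms: lithium diethylcuprate, [Li+].CC[Cu-]CC
Why: Acylation of an organocuprate by the acid chloride stops at the ketone; the hindered C29 ester and the vinyl group are inert at −78 °C.

Step 15
Reactants: 22 ethyl ketone
Product: 24 primary alcohol (13β-(2-hydroxyethyl); C11–OH), via B-alkyl-9-borabicyclononane 23 (not isolated)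
Conditions: 9-BBN, THF, 23 to 50 °C; H2O2, aq. NaOH, 0 °C
Reagents that add atoms: hydrogen peroxide, OO
Why: Anti-Markovnikov hydroboration–oxidation of the vinyl group; 9-BBN selects the terminal alkene over the ketone, which is shielded by the quaternary C14.

Step 16
Reactants: 24 primary alcohol
Product: 25 primary iodide (13β-(2-iodoethyl))
Conditions: I2, PPh3, imidazole, CH2Cl2, 0 to 23 °C
Reagents that add atoms: iodine, II
Why: Appel iodination of an unhindered primary alcohol.

Step 17
Reactants: 25 keto iodide
Product: 26 tricyclic C/D/E ketone (8-oxo; 9-methyl as both epimers; 13α- and 14β-methyl)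
Conditions: KN(SiMe3)2, THF, −78 to 0 °C
Reagents that add atoms: none
Why: Intramolecular enolate alkylation (6-exo-tet) forms C9–C11 and ring C; C14 is quaternary, so the ketone can enolise only toward C9. The C9 configuration is of no consequence because C9 becomes cationic in step 22.

Step 18
Reactants: 27 2,3-dimethoxytoluene
Product: 28 3,4-dimethoxy-2-methylbenzaldehyde
Conditions: Cl2CHOMe, TiCl4, CH2Cl2, 0 °C; H2O
Reagents that add atoms: dichloromethyl methyl ether, COC(Cl)Cl; water, O
Why: Rieche formylation; substitution goes para to the unhindered methoxy group and ortho to the methyl, the carbon that becomes C5.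

Step 19
Reactants: 28 3,4-dimethoxy-2-methylbenzaldehyde
Product: 29 1-ethynyl-3,4-dimethoxy-2-methylbenzene
Conditions: MeC(O)C(N2)P(O)(OMe)2, K2CO3, MeOH, 23 °C
Reagents that add atoms: dimethyl (1-diazo-2-oxopropyl)phosphonate, COP(=O)(OC)C(=[N+]=[N-])C(C)=O
Why: Ohira–Bestmann homologation of an aryl aldehyde to the terminal alkyne, whose two carbons become C6 and C7.

Step 20
Reactants: 26 tricyclic ketone; 29 aryl alkyne
Product: 31 8-hydroxy-8-[(3,4-dimethoxy-2-methylphenyl)ethynyl] tricycle (C8 and C9 as mixtures), via lithium acetylide 30 (not isolated)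
Conditions: 29, n-BuLi, THF, −78 °C; CeCl3; 26, −78 to 0 °C
Reagents that add atoms: none
Why: 1,2-Addition of a cerium-modified acetylide to a hindered, enolisable ketone forms C7–C8. A linear acetylide is the nucleophile that 2,2,6-trisubstituted cyclohexanones accept, and the cerium salt suppresses enolisation; the hindered C29 ester should not compete.

Step 21
Reactants: 31 propargylic alcohol
Product: 32 8-hydroxy-8-[2-(3,4-dimethoxy-2-methylphenyl)ethyl] tricycle
Conditions: H2 (1 atm), Pd/C, EtOAc, 23 °C
Reagents that add atoms: none
Why: Catalytic hydrogenation of the alkyne to the C6–C7 ethano link; no other C=C bond is present.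

Step 22
Reactants: 32 tertiary alcohol
Product: 33 methyl 2,3-dimethoxy-24-nor-D:A-friedooleana-1,3,5(10)-trien-29-oate (8α-H drawn; 9β-methyl)
Conditions: BF3·OEt2, CH2Cl2, −40 to 0 °C
Reagents that add atoms: none
Why: Friedel–Crafts cyclialkylation of the Bogert–Cook type: ionisation at C8 and a 1,2-hydride shift from C9 (or elimination and reprotonation) give the tertiary C9 cation, which the arene captures at C10, para to the C3 methoxy group, closing the six-membered ring B. Attack anti to the axial C26 methyl gives 9α-aryl/9β-methyl from either C8 epimer, as in the analogous closure of podocarpane-type systems; C8 is later made planar.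

Step 23
Reactants: 33 pentacyclic dimethyl ether
Product: 34 methyl 2,3-dimethoxy-6-oxo-24-nor-D:A-friedooleana-1,3,5(10)-trien-29-oate
Conditions: CrO3, AcOH–H2O, 23 °C
Reagents that add atoms: chromium trioxide, O=[Cr](=O)=O
Why: Benzylic oxidation of the ring methylene C6, which is activated para to the C2 methoxy group; the aryl methyl C23 and the tertiary C–H bonds react more slowly.

Step 24
Reactants: 34 6-ketone
Product: 36 methyl 2,3-dimethoxy-6-oxo-24-nor-D:A-friedooleana-1,3,5(10),7-tetraen-29-oate, via silyl enol ether 35 (not isolated)
Conditions: LiN(SiMe3)2, Me3SiCl, THF, −78 °C; Pd(OAc)2, MeCN, 23 °C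
Reagents that add atoms: none
Why: Saegusa–Ito dehydrogenation; the ketone can enolise only toward C7 and the only β-hydrogen is on C8, so C7=C8 forms and either C8 epimer converges.

Step 25
Reactants: 36 enone dimethyl ether
Product: 37 methyl 2,3-dihydroxy-6-oxo-24-nor-D:A-friedooleana-1,3,5(10),7-tetraen-29-oate (6-oxopristimerol)
Conditions: BBr3, CH2Cl2, −78 to −20 °C
Reagents that add atoms: none
Why: Lewis-acid cleavage of both aryl methyl ethers; the hindered C29 methyl ester is expected to survive at low temperature.

Step 26
Reactants: 37 catechol; 38 tingenone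
Product: 40 CNP0228258.2 (the target; dioxane with O3–C4' and O2–C3', 3'-hemiketal), via o-quinone 39 (not isolated)
Conditions: Ag2O, Et2O, 0 °C, filter; 38, PhMe, 23 °C, dark
Reagents that add atoms: none
Why: Oxidation of the catechol to the o-quinone and inverse-electron-demand hetero-Diels–Alder reaction with the C3'=C4' enol of the diosphenol in 38. The nucleophilic C4' should bond to O3, because the phenoxide developing at O2 is conjugated with the C6 ketone, and O2 then closes on C3'; suprafacial addition makes the two C–O bonds cis. The two faces of 38 are not strongly differentiated, so the isomer formed on the face opposite to C25' is to be expected as well and has to be separated.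

## Compound list

1 | 3-methylcyclohex-2-en-1-one | CC1=CC(=O)CCC1 | starting material
2 | rac-3,6-dimethylcyclohex-2-en-1-one | CC1CCC(C)=CC1=O | intermediate
3 | 2-(tert-butyldimethylsilyloxy)-1,4-dimethylcyclohexa-1,3-diene | CC1=C(O[Si](C)(C)C(C)(C)C)C=C(C)CC1 | intermediate
4 | methyl vinyl ketone (but-3-en-2-one) | CC(=O)C=C | starting material
5 | endo-1-[1,4-dimethyl-5-(tert-butyldimethylsilyloxy)bicyclo[2.2.2]oct-5-en-2-yl]ethanone (acetyl syn to the enol ether bridge) | CC(=O)[C@@H]1C[C@@]2(C)CC[C@]1(C)C=C2O[Si](C)(C)C(C)(C)C | intermediate
6 | ethyl (E)-3-[1,4-dimethyl-5-(tert-butyldimethylsilyloxy)bicyclo[2.2.2]oct-5-en-2-yl]but-2-enoate | CCOC(=O)/C=C(\C)[C@@H]1C[C@@]2(C)CC[C@]1(C)C=C2O[Si](C)(C)C(C)(C)C | intermediate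
7 | (E)-3-[1,4-dimethyl-5-(tert-butyldimethylsilyloxy)bicyclo[2.2.2]oct-5-en-2-yl]but-2-en-1-ol | OC/C=C(\C)[C@@H]1C[C@@]2(C)CC[C@]1(C)C=C2O[Si](C)(C)C(C)(C)C | intermediate
8 | (E)-3-[1,4-dimethyl-5-(tert-butyldimethylsilyloxy)bicyclo[2.2.2]oct-5-en-2-yl]but-2-en-1-yl acetate | CC(=O)OC/C=C(\C)[C@@H]1C[C@@]2(C)CC[C@]1(C)C=C2O[Si](C)(C)C(C)(C)C | intermediate
9 | tert-butyldimethylsilyl 3-[(E)-4-acetoxybut-2-en-2-yl]-4-formyl-1,4-dimethylcyclohexane-1-carboxylate (not isolated) | CC(=O)OC/C=C(\C)[C@@H]1C[C@](C)(C(=O)O[Si](C)(C)C(C)(C)C)CC[C@]1(C)C=O | intermediate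
10 | 3-[(E)-4-acetoxybut-2-en-2-yl]-4-(hydroxymethyl)-1,4-dimethylcyclohexane-1-carboxylic acid (CO2H, butenyl, CH2OH α; methyls β) | CC(=O)OC/C=C(\C)[C@@H]1C[C@](C)(C(=O)O)CC[C@]1(C)CO | intermediate
11 | methyl 3-[(E)-4-acetoxybut-2-en-2-yl]-4-(hydroxymethyl)-1,4-dimethylcyclohexane-1-carboxylate | CC(=O)OC/C=C(\C)[C@@H]1C[C@](C)(C(=O)OC)CC[C@]1(C)CO | intermediate
12 | methyl 3-[(E)-4-acetoxybut-2-en-2-yl]-4-(iodomethyl)-1,4-dimethylcyclohexane-1-carboxylate | CC(=O)OC/C=C(\C)[C@@H]1C[C@](C)(C(=O)OC)CC[C@]1(C)CI | intermediate
13 | methyl methacrylate | C=C(C)C(=O)OC | starting material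
14 | methyl 3-[(E)-4-acetoxybut-2-en-2-yl]-4-(4-methoxy-3-methyl-4-oxobutyl)-1,4-dimethylcyclohexane-1-carboxylate (both C14 epimers) | CC(=O)OC/C=C(\C)[C@@H]1C[C@](C)(C(=O)OC)CC[C@]1(C)CCC(C)C(=O)OC | intermediate
15 | 4-[2-[(E)-4-hydroxybut-2-en-2-yl]-4-(methoxycarbonyl)-1,4-dimethylcyclohexyl]-2-methylbutanoic acid (both C14 epimers) | OC/C=C(\C)[C@@H]1C[C@](C)(C(=O)OC)CC[C@]1(C)CCC(C)C(=O)O | intermediate
16 | mixed anhydride of 15 with 2,4,6-trichlorobenzoic acid (not isolated) | OC/C=C(\C)[C@@H]1C[C@](C)(C(=O)OC)CC[C@]1(C)CCC(C)C(=O)OC(=O)c1c(Cl)cc(Cl)cc1Cl | intermediate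
17 | ten-membered (E)-allylic lactone fused to ring E (key-step precursor; both C14 epimers) | COC(=O)[C@]1(C)CC[C@]2(C)CCC(C)C(=O)OC/C=C(\C)[C@@H]2C1 | intermediate
18 | (Z)-O-trimethylsilyl ketene acetal of 17 (C15 cis to OSiMe3, anti to the ring oxygen; not isolated) | COC(=O)[C@]1(C)CC[C@]2(C)CC/C(C)=C(\O[Si](C)(C)C)OC/C=C(\C)[C@@H]2C1 | intermediate
19 | trimethylsilyl ester of 20 (not isolated) | COC(=O)[C@]1(C)CC[C@]2(C)CC[C@](C)(C(=O)O[Si](C)(C)C)[C@@](C)(C=C)[C@@H]2C1 | intermediate
20 | ring D/E cis-bicyclic acid with 14α-carboxyl, 14β-methyl, 13α-methyl, 13β-vinyl (key-step product) | COC(=O)[C@]1(C)CC[C@]2(C)CC[C@](C)(C(=O)O)[C@@](C)(C=C)[C@@H]2C1 | intermediate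
21 | acid chloride of 20 (not isolated) | COC(=O)[C@]1(C)CC[C@]2(C)CC[C@](C)(C(Cl)=O)[C@@](C)(C=C)[C@@H]2C1 | intermediate
22 | 14α-propanoyl-13β-vinyl bicycle (ethyl ketone) | COC(=O)[C@]1(C)CC[C@]2(C)CC[C@](C)(C(=O)CC)[C@@](C)(C=C)[C@@H]2C1 | intermediate
23 | B-alkyl-9-borabicyclo[3.3.1]nonane from 22 (not isolated) | COC(=O)[C@]1(C)CC[C@]2(C)CC[C@](C)(C(=O)CC)[C@@](C)(CCB3C4CCCC3CCC4)[C@@H]2C1 | intermediate
24 | 14α-propanoyl-13β-(2-hydroxyethyl) bicycle | COC(=O)[C@]1(C)CC[C@]2(C)CC[C@](C)(C(=O)CC)[C@@](C)(CCO)[C@@H]2C1 | intermediate
25 | 14α-propanoyl-13β-(2-iodoethyl) bicycle | COC(=O)[C@]1(C)CC[C@]2(C)CC[C@](C)(C(=O)CC)[C@@](C)(CCI)[C@@H]2C1 | intermediate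
26 | tricyclic C/D/E 8-ketone with 9-methyl (both C9 epimers) | COC(=O)[C@]1(C)CC[C@]2(C)CC[C@]3(C)C(=O)C(C)CC[C@@]3(C)[C@@H]2C1 | intermediate
27 | 2,3-dimethoxytoluene | COc1cccc(C)c1OC | starting material
28 | 3,4-dimethoxy-2-methylbenzaldehyde | COc1ccc(C=O)c(C)c1OC | intermediate
29 | 1-ethynyl-3,4-dimethoxy-2-methylbenzene | COc1ccc(C#C)c(C)c1OC | intermediate
30 | lithium (3,4-dimethoxy-2-methylphenyl)acetylide (not isolated) | [Li]C#Cc1ccc(OC)c(OC)c1C | intermediate
31 | 8-hydroxy-8-(arylethynyl) tricycle (C8, C9 mixtures) | COC(=O)[C@]1(C)CC[C@]2(C)CC[C@]3(C)C(O)(C#Cc4ccc(OC)c(OC)c4C)C(C)CC[C@@]3(C)[C@@H]2C1 | intermediate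
32 | 8-hydroxy-8-(2-arylethyl) tricycle (C8, C9 mixtures) | COC(=O)[C@]1(C)CC[C@]2(C)CC[C@]3(C)C(O)(CCc4ccc(OC)c(OC)c4C)C(C)CC[C@@]3(C)[C@@H]2C1 | intermediate
33 | methyl 2,3-dimethoxy-24-nor-D:A-friedooleana-1,3,5(10)-trien-29-oate (8α-H) | COC(=O)[C@]1(C)CC[C@]2(C)CC[C@]3(C)[C@H]4CCc5c(cc(OC)c(OC)c5C)[C@]4(C)CC[C@@]3(C)[C@@H]2C1 | intermediate
34 | methyl 2,3-dimethoxy-6-oxo-24-nor-D:A-friedooleana-1,3,5(10)-trien-29-oate | COC(=O)[C@]1(C)CC[C@]2(C)CC[C@]3(C)[C@H]4CC(=O)c5c(cc(OC)c(OC)c5C)[C@]4(C)CC[C@@]3(C)[C@@H]2C1 | intermediate
35 | 6-trimethylsilyloxy-6-ene of 34 (not isolated) | COC(=O)[C@]1(C)CC[C@]2(C)CC[C@]3(C)[C@H]4C=C(O[Si](C)(C)C)c5c(cc(OC)c(OC)c5C)[C@]4(C)CC[C@@]3(C)[C@@H]2C1 | intermediate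
36 | methyl 2,3-dimethoxy-6-oxo-24-nor-D:A-friedooleana-1,3,5(10),7-tetraen-29-oate | COC(=O)[C@]1(C)CC[C@]2(C)CC[C@]3(C)C4=CC(=O)c5c(cc(OC)c(OC)c5C)[C@]4(C)CC[C@@]3(C)[C@@H]2C1 | intermediate
37 | methyl 2,3-dihydroxy-6-oxo-24-nor-D:A-friedooleana-1,3,5(10),7-tetraen-29-oate (6-oxopristimerol) | COC(=O)[C@]1(C)CC[C@]2(C)CC[C@]3(C)C4=CC(=O)c5c(cc(O)c(O)c5C)[C@]4(C)CC[C@@]3(C)[C@@H]2C1 | intermediate
38 | tingenone | CC1=C(O)C(=O)C=C2C1=CC=C1[C@@]2(C)CC[C@@]3(C)[C@@H]4C[C@@H](C)C(=O)C[C@]4(C)CC[C@]13C | starting material
39 | o-quinone of 37: methyl 2,3,6-trioxo-24-nor-D:A-friedooleana-1(10),4,7-trien-29-oate (not isolated) | COC(=O)[C@]1(C)CC[C@]2(C)CC[C@]3(C)C4=CC(=O)C5=C(C)C(=O)C(=O)C=C5[C@]4(C)CC[C@@]3(C)[C@@H]2C1 | intermediate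
40 | CNP0228258.2 | COC(=O)[C@]1(C)CC[C@]2(C)CC[C@]3(C)C4=CC(=O)c5c(cc6c(c5C)O[C@]5(C)C7=CC=C8[C@@](C)(CC[C@@]9(C)[C@@H]%10C[C@@H](C)C(=O)C[C@]%10(C)CC[C@]89C)C7=CC(=O)[C@]5(O)O6)[C@]4(C)CC[C@@]3(C)[C@@H]2C1 | target

## Step count and uncertain steps

Total: 26 steps. Longest linear sequence: 24 steps (steps 1–17 and 20–26, from 1); the arene branch is 2 steps (18–19).

**Step 13 (key step).** The most likely failure is enolisation to the ketene acetal with C15 syn to the ring oxygen. A ten-membered ring accommodates that isomer easily, and its chair would deliver the 14-epimer with cis methyls. The second risk is a rearrangement too slow at two fully substituted termini, so that C-silylation or fragmentation of the enolate takes over. The C14 epimers of 17 are diastereomers and may enolise differently; they can be separated and tested one by one. Fallback, from 12 back to 20: the quaternary C14 is made after the ring contraction instead of in it. Giese addition of 12 to methyl acrylate gives the chain without C26, diester F1. Saponification gives hydroxy acid F2 and Yamaguchi lactonisation the 26-nor lactone F3. Its ring contraction has only one quaternary terminus, and the ketene acetal geometry no longer matters because C14 is enolised again; it gives the 14-H acid F4. The dianion of F4 (LiN(iPr)2, 2.2 equiv, THF–HMPA) is methylated with MeI from the β face, anti to the axial C27 methyl and on the convex side of the cis-bicycle, to give 20.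

**Step 26.** Poor facial selectivity on 38 is the main risk, giving the isomer with both C–O bonds on the face opposite to C25'. Loss of the o-quinone by tautomerisation or self-reaction before it is captured is the second. Fallback, from 38 and 37 back to 40: a condensation replaces the cycloaddition. The enol of 38 is oxidised with dimethyldioxirane to the 4'-hydroxy-2',3'-dione F5. With camphorsulfonic acid and molecular sieves in PhMe, the more nucleophilic O3–H of 37 substitutes the C4' hydroxyl through the dienyl-stabilised C4' cation, and O2–H then closes on the C3' ketone as the hemiketal.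

**Step 22.** The C8 cation sits next to the quaternary C14, so a Wagner–Meerwein shift of C26 (the start of a backbone rearrangement) can outrun capture by the arene; closure at C8 to a spiro-indane is a second diversion. Fallback, from 26 back to 36, with no cation near C14 and acylation in place of alkylation for ring B: Pd-catalysed α-arylation of 26 with 5-bromo-1,2-dimethoxy-3-methylbenzene (COc1cc(Br)cc(C)c1OC; Pd(OAc)2, P(tBu)3, NaOtBu, PhMe, 80 °C) should place the aryl group on C9 anti to C26, giving aryl ketone F6. Lithium ethoxyacetylide adds to C8 to give carbinol F7. Meyer–Schuster rearrangement gives unsaturated ester F8, and saponification gives acid F9. Friedel–Crafts acylation (P2O5 in CH3SO3H) at C5 closes ring B directly at the enone level of 36, which also saves steps 23 and 24.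

**Step 12.** Ring strain of the ten-membered lactone may divert the activated acid into the diolide and higher oligomers. Fallback, from 15 back to 17: the roles of the two ends are reversed in a Mitsunobu macrolactonisation (PPh3, diisopropyl azodicarboxylate, PhMe, high dilution), in which the allylic C11 is activated and the carboxylate is the nucleophile; no new compound arises.

**Step 3.** The enantioselectivity may be insufficient on a diene that is substituted at both termini, and stepwise Mukaiyama–Michael addition without ring closure or loss of the silyl group may compete. Fallback, from 3 and 4 back to 5: the cycloaddition is run thermally (PhMe, 110 °C) to the racemate, and the enantiomers are separated by preparative chromatography on a chiral stationary phase; the unwanted enantiomer ent-5 F10 is set aside.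

## Further compounds

F1 | step 13 | methyl 3-[(E)-4-acetoxybut-2-en-2-yl]-4-(4-methoxy-4-oxobutyl)-1,4-dimethylcyclohexane-1-carboxylate | CC(=O)OC/C=C(\C)[C@@H]1C[C@](C)(C(=O)OC)CC[C@]1(C)CCCC(=O)OC
F2 | step 13 | 4-[2-[(E)-4-hydroxybut-2-en-2-yl]-4-(methoxycarbonyl)-1,4-dimethylcyclohexyl]butanoic acid | OC/C=C(\C)[C@@H]1C[C@](C)(C(=O)OC)CC[C@]1(C)CCCC(=O)O
F3 | step 13 | 26-nor ten-membered (E)-allylic lactone | COC(=O)[C@]1(C)CC[C@]2(C)CCCC(=O)OC/C=C(\C)[C@@H]2C1
F4 | step 13 | 26-nor ring D/E acid with C14–H (either C14 epimer) | COC(=O)[C@]1(C)CC[C@]2(C)CCC(C(=O)O)[C@@](C)(C=C)[C@@H]2C1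
F5 | step 26 | 4'-hydroxy-2',3'-dione derived from tingenone (either C4' epimer) | CC1(O)C(=O)C(=O)C=C2C1=CC=C1[C@@]2(C)CC[C@@]3(C)[C@@H]4C[C@@H](C)C(=O)C[C@]4(C)CC[C@]13C
F6 | step 22 | 9α-(3,4-dimethoxy-5-methylphenyl)-9β-methyl tricyclic 8-ketone | COC(=O)[C@]1(C)CC[C@]2(C)CC[C@]3(C)C(=O)[C@](C)(c4cc(C)c(OC)c(OC)c4)CC[C@@]3(C)[C@@H]2C1
F7 | step 22 | 8-(ethoxyethynyl)-8-hydroxy derivative of F6 | COC(=O)[C@]1(C)CC[C@]2(C)CC[C@]3(C)C(O)(C#COCC)[C@](C)(c4cc(C)c(OC)c(OC)c4)CC[C@@]3(C)[C@@H]2C1
F8 | step 22 | ethyl ester with exocyclic C8=C7 (Meyer–Schuster product) | COC(=O)[C@]1(C)CC[C@]2(C)CC[C@]3(C)C(=CC(=O)OCC)[C@](C)(c4cc(C)c(OC)c(OC)c4)CC[C@@]3(C)[C@@H]2C1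
F9 | step 22 | carboxylic acid from F8 | COC(=O)[C@]1(C)CC[C@]2(C)CC[C@]3(C)C(=CC(=O)O)[C@](C)(c4cc(C)c(OC)c(OC)c4)CC[C@@]3(C)[C@@H]2C1
F0 | step 12 | none | none
F10 | step 3 | ent-5 | CC(=O)[C@H]1C[C@]2(C)CC[C@@]1(C)C=C2O[Si](C)(C)C(C)(C)C
A1 | alternative 1 | 7'-oxo-11'-ene pentacycle, catechol dimethyl ether | COc1cc2c(c(C)c1OC)CC(=O)[C@H]1[C@@]2(C)C=C[C@@]2(C)[C@@H]3C[C@@H](C)C(=O)C[C@]3(C)CC[C@]12C
A2 | alternative 2 | target as C2' dimethyl ketal and C21' dioxolane | COC(=O)[C@]1(C)CC[C@]2(C)CC[C@]3(C)C4=CC(=O)c5c(cc6c(c5C)O[C@]5(C)C7=CC=C8[C@@](C)(CC[C@@]9(C)[C@@H]%10C[C@@H](C)C%11(OCCO%11)C[C@]%10(C)CC[C@]89C)C7=CC(OC)(OC)[C@]5(O)O6)[C@]4(C)CC[C@@]3(C)[C@@H]2C1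
A3 | alternative 3 | 7',8'-dihydrotingenol dimethyl ether | COc1cc2c(c(C)c1OC)CC[C@H]1[C@@]2(C)CC[C@@]2(C)[C@@H]3C[C@@H](C)C(=O)C[C@]3(C)CC[C@]12C
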